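**Retrosynthetic overview**

1. Target 20 ⇐ hydrogenolysis of octa-O-benzyl ether 19 ⇐ syn hydroboration–oxidation of 4-aryl-flav-3-ene 17, which sets upper C3 and C4 anti to the C2 aryl (2,3-trans-3,4-trans = 4α).
2. 17 ⇐ Negishi C4–C8 coupling of flavanone enol triflate 11 with the 8-zincio derivative of bromide 16.
3. 16 ⇐ (+)-catechin 12 (phenol benzylation, C8 bromination, 3-O-benzylation); this supplies the lower unit with both its stereocentres.
4. 11 ⇐ (2S)-flavanone 9 ⇐ catalytic asymmetric intramolecular oxa-Michael cyclisation/decarboxylation of alkylidene β-keto ester 8 (key ring closure, sets upper C2).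
5. 8 ⇐ Knoevenagel of β-keto ester 5 and aldehyde 7. Ring order: all aromatic rings and the lower pyran are bought; the upper pyran is the only ring made.

The bifunctional thiourea (epi-quinine- or epi-quinidine-derived) is used as the pseudo-enantiomer that gives the (2S)-flavanone.

**Upper unit**

Step 1
Reactants: 1 methyl 2,4-dihydroxybenzoate; 2 benzyl bromide
Product: 3 methyl 4-(benzyloxy)-2-hydroxybenzoate
Conditions: BnBr (1.05 eq), K2CO3, acetone, reflux
Reagents that add atoms: benzyl bromide (2), BrCc1ccccc1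
Why: Williamson etherification; the 2-OH is hydrogen-bonded to the ester carbonyl, so only the 4-OH is alkylated.

Step 2
Reactants: 3; 4 tert-butyl acetate
Product: 5 tert-butyl 3-[4-(benzyloxy)-2-hydroxyphenyl]-3-oxopropanoate
Conditions: LDA (4.2 eq), t-BuOAc (4 eq), THF, −78 °C; add 3, −78 → 0 °C; AcOH quench
Reagents that add atoms: tert-butyl acetate (4), CC(=O)OC(C)(C)C
Why: Crossed Claisen condensation; excess ester enolate covers deprotonation of the phenol and of the product, and the tert-butyl ester resists lactonisation to the coumarin.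

Step 3
Reactants: 6 3,4-dihydroxybenzaldehyde; 2 benzyl bromide
Product: 7 3,4-bis(benzyloxy)benzaldehyde
Conditions: BnBr (2.3 eq), K2CO3, DMF, 60 °C
Reagents that add atoms: benzyl bromide (2), BrCc1ccccc1
Why: Double Williamson etherification of the catechol.

Step 4
Reactants: 5; 7
Product: 8 tert-butyl 2-[4-(benzyloxy)-2-hydroxybenzoyl]-3-[3,4-bis(benzyloxy)phenyl]prop-2-enoate (alkylidene β-keto ester, E/Z mixture, used as such)
Conditions: piperidine (10 mol%), AcOH (10 mol%), 4 Å MS, toluene, rt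
Reagents that add atoms: none (water is lost)
Why: Knoevenagel condensation of the active methylene with the aldehyde; mild conditions keep racemic background cyclisation low.

Step 5 (key ring closure)
Reactants: 8
Product: 9 (2S)-7-(benzyloxy)-2-[3,4-bis(benzyloxy)phenyl]-2,3-dihydro-4H-chromen-4-one [(S)-tri-O-benzylbutin]
Conditions: 9-amino(9-deoxy)-epi-quinine or -epi-quinidine 3,5-bis(CF3)phenyl thiourea (10 mol%, pseudo-enantiomer chosen for the 2S configuration of 9), toluene, −25 °C; then TsOH·H2O (0.5 eq), 80 °C, one pot; recrystallise to raise ee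
Reagents that add atoms: none (isobutene and CO2 are lost)
Why: Intramolecular 6-endo oxa-Michael addition of the phenol to the doubly activated alkene, with the bifunctional thiourea/amine catalyst choosing the enantioface to set C2 as S; acid then removes the tert-butyl ester and the β-keto acid decarboxylates.

Step 6
Reactants: 9; 10 Comins' reagent [N-(5-chloro-2-pyridyl)bis(trifluoromethanesulfonimide)]
Product: 11 (2S)-7-(benzyloxy)-2-[3,4-bis(benzyloxy)phenyl]-2H-chromen-4-yl trifluoromethanesulfonate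
Conditions: LiHMDS (1.1 eq), THF, −78 °C; Comins' reagent (1.2 eq), −78 → −30 °C
Reagents that add atoms: Comins' reagent (10), FC(F)(F)S(=O)(=O)N(c1ccc(Cl)cn1)S(=O)(=O)C(F)(F)F
Why: Kinetic enolate O-triflation; the lithium enolate is kept cold so that retro-oxa-Michael ring opening cannot racemise C2.

**Lower unit**

Step 7
Reactants: 12 (+)-catechin (2R,3S); 2 benzyl bromide
Product: 13 (2R,3S)-5,7-bis(benzyloxy)-2-[3,4-bis(benzyloxy)phenyl]chroman-3-ol (5,7,3',4'-tetra-O-benzylcatechin)
Conditions: BnBr (4.4 eq), K2CO3, DMF, 0 °C → rt, Ar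
Reagents that add atoms: benzyl bromide (2), BrCc1ccccc1
Why: Williamson etherification of the four phenols only; K2CO3 does not deprotonate the secondary 3-OH or epimerise C2.

Step 8
Reactants: 13; 14 N-bromosuccinimide
Product: 15 (2R,3S)-8-bromo-5,7-bis(benzyloxy)-2-[3,4-bis(benzyloxy)phenyl]chroman-3-ol
Conditions: NBS (1.0 eq), CH2Cl2, −40 → 0 °C
Reagents that add atoms: N-bromosuccinimide (14), O=C1CCC(=O)N1Br
Why: Electrophilic aromatic bromination; C8 is the most nucleophilic position of the benzylated phloroglucinol ring, so the future coupling site is fixed regiospecifically.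

Step 9
Reactants: 15; 2 benzyl bromide
Product: 16 (2R,3S)-3,5,7-tris(benzyloxy)-2-[3,4-bis(benzyloxy)phenyl]-8-bromochroman
Conditions: NaH (1.3 eq), BnBr (1.3 eq), TBAI (cat.), THF/DMF, 0 °C → rt
Reagents that add atoms: benzyl bromide (2), BrCc1ccccc1
Why: Williamson etherification removes the only acidic proton before metalation, and this benzyl group leaves with the others at the end.

**Union and endgame**

Step 10
Reactants: 11; 16
Product: 17 (2R,3S)-3,5,7-tris(benzyloxy)-2-[3,4-bis(benzyloxy)phenyl]-8-{(2S)-7-(benzyloxy)-2-[3,4-bis(benzyloxy)phenyl]-2H-chromen-4-yl}chroman (4-aryl-flav-3-ene)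
Conditions: 16 (1.3 eq), t-BuLi (2.6 eq), THF, −78 °C; ZnCl2 (1.4 eq), −78 °C → rt; then 11 (1.0 eq), XPhos Pd G3 (5 mol%), THF, rt → 50 °C
Reagents that add atoms: none
Why: Br–Li exchange and transmetalation give the C8 arylzinc, and Negishi coupling with the vinyl triflate forms the C4–C8 bond under base-free conditions that leave C2 untouched.

Step 11
Reactants: 17; 18 hydrogen peroxide
Product: 19 (2R,3S,4S)-7-(benzyloxy)-2-[3,4-bis(benzyloxy)phenyl]-4-{(2R,3S)-3,5,7-tris(benzyloxy)-2-[3,4-bis(benzyloxy)phenyl]chroman-8-yl}chroman-3-ol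
Conditions: BH3·SMe2 (5 eq), THF, 0 °C → rt; then 3 M NaOH, 30% H2O2, 0 °C → rt
Reagents that add atoms: hydrogen peroxide (18), OO (borane supplies only H)
Why: Hydroboration–oxidation; H–B adds syn to the face anti to the C2 aryl with boron at C3 (C4 is fully substituted and doubly benzylic), and oxidation with retention gives 3-OH trans to the 2-aryl and the 4-aryl trans to 3-OH.

Step 12
Reactants: 19
Product: 20 fisetinidol-(4α,8)-catechin
Conditions: H2 (1 atm), 20% Pd(OH)2/C, THF/MeOH (1:1), rt; filter, lyophilise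
Reagents that add atoms: none
Why: Hydrogenolysis of all eight benzyl ethers (seven aryl, one alkyl) without touching the interflavan C–C bond or any stereocentre.

**Compound list**

1 | methyl 2,4-dihydroxybenzoate | COC(=O)c1ccc(O)cc1O | starting material
2 | benzyl bromide | BrCc1ccccc1 | starting material (reagent)
3 | methyl 4-(benzyloxy)-2-hydroxybenzoate | COC(=O)c1ccc(OCc2ccccc2)cc1O | intermediate
4 | tert-butyl acetate | CC(=O)OC(C)(C)C | starting material (reagent)
5 | tert-butyl 3-[4-(benzyloxy)-2-hydroxyphenyl]-3-oxopropanoate | CC(C)(C)OC(=O)CC(=O)c1ccc(OCc2ccccc2)cc1O | intermediate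
6 | 3,4-dihydroxybenzaldehyde | O=Cc1ccc(O)c(O)c1 | starting material
7 | 3,4-bis(benzyloxy)benzaldehyde | O=Cc1ccc(OCc2ccccc2)c(OCc2ccccc2)c1 | intermediate
8 | tert-butyl 2-[4-(benzyloxy)-2-hydroxybenzoyl]-3-[3,4-bis(benzyloxy)phenyl]prop-2-enoate (E/Z) | CC(C)(C)OC(=O)C(=Cc1ccc(OCc2ccccc2)c(OCc2ccccc2)c1)C(=O)c1ccc(OCc2ccccc2)cc1O | intermediate
9 | (2S)-7-(benzyloxy)-2-[3,4-bis(benzyloxy)phenyl]chroman-4-one | O=C1C[C@@H](c2ccc(OCc3ccccc3)c(OCc3ccccc3)c2)Oc2cc(OCc3ccccc3)ccc12 | intermediate
10 | Comins' reagent | FC(F)(F)S(=O)(=O)N(c1ccc(Cl)cn1)S(=O)(=O)C(F)(F)F | starting material (reagent)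
11 | (2S)-7-(benzyloxy)-2-[3,4-bis(benzyloxy)phenyl]-2H-chromen-4-yl triflate | FC(F)(F)S(=O)(=O)OC1=C[C@@H](c2ccc(OCc3ccccc3)c(OCc3ccccc3)c2)Oc2cc(OCc3ccccc3)ccc12 | intermediate
12 | (+)-catechin (2R,3S) | Oc1cc(O)c2c(c1)O[C@H](c1ccc(O)c(O)c1)[C@@H](O)C2 | starting material
13 | 5,7,3',4'-tetra-O-benzyl-(+)-catechin | O(Cc7ccccc7)c1cc(OCc7ccccc7)c2c(c1)O[C@H](c8ccc(OCc7ccccc7)c(OCc7ccccc7)c8)[C@@H](O)C2 | intermediate
14 | N-bromosuccinimide | O=C1CCC(=O)N1Br | starting material (reagent)
15 | 8-bromo-5,7,3',4'-tetra-O-benzylcatechin | O(Cc7ccccc7)c1cc(OCc7ccccc7)c2c(c1Br)O[C@H](c8ccc(OCc7ccccc7)c(OCc7ccccc7)c8)[C@@H](O)C2 | intermediate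
16 | 8-bromo-3,5,7,3',4'-penta-O-benzylcatechin | O(Cc7ccccc7)c1cc(OCc7ccccc7)c2c(c1Br)O[C@H](c8ccc(OCc7ccccc7)c(OCc7ccccc7)c8)[C@@H](OCc7ccccc7)C2 | intermediate
17 | octa-O-benzyl 4-(catechin-8-yl)-flav-3-ene (upper 2S; lower 2R,3S) | O(Cc7ccccc7)c1cc(OCc7ccccc7)c2c(c1C5=C[C@@H](c8ccc(OCc7ccccc7)c(OCc7ccccc7)c8)Oc6cc(OCc7ccccc7)ccc56)O[C@H](c8ccc(OCc7ccccc7)c(OCc7ccccc7)c8)[C@@H](OCc7ccccc7)C2 | intermediate
18 | hydrogen peroxide | OO | starting material (reagent)
19 | octa-O-benzyl fisetinidol-(4α,8)-catechin, upper 3-OH free (upper 2R,3S,4S; lower 2R,3S) | O(Cc7ccccc7)c1cc(OCc7ccccc7)c2c(c1[C@H]5[C@H](O)[C@@H](c8ccc(OCc7ccccc7)c(OCc7ccccc7)c8)Oc6cc(OCc7ccccc7)ccc56)O[C@H](c8ccc(OCc7ccccc7)c(OCc7ccccc7)c8)[C@@H](OCc7ccccc7)C2 | intermediate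
20 | fisetinidol-(4α,8)-catechin | Oc1ccc2c(c1)O[C@H](c1ccc(O)c(O)c1)[C@@H](O)[C@@H]2c1c(O)cc(O)c2c1O[C@H](c1ccc(O)c(O)c1)[C@@H](O)C2 | target

**Step count**

Total steps: 12.
Longest linear sequence: 8 (steps 1, 2, 4, 5, 6, 10, 11, 12). The side branches are step 3 and steps 7–9.

**Steps most likely to fail, with fallbacks**

- **Step 5 (enantioselectivity of the oxa-Michael, or ee erosion during acidic decarboxylation of the electron-rich flavanone).** Fallback: close the same ring racemically by base-mediated oxa-Michael cyclisation of the simple 2'-hydroxychalcone (from 4-benzyloxy-2-hydroxyacetophenone and 7), then resolve rac-9 by Ru–TsDPEN transfer-hydrogenation kinetic resolution, recovering (S)-9. Any residual antipode is removed as a diastereomer after step 10.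
- **Step 10 (coupling of a di-ortho-substituted arylzinc with a hindered, sensitive enol triflate).** Fallback: skip the triflate and palladium; add the aryllithium from 16 to ketone 9 as its organocerium (CeCl3, THF, −78 °C) and dehydrate the tertiary benzylic alcohol (Burgess reagent) to the same flavene 17.
- **Step 11 (rate, facial selectivity or C2–O cleavage in hydroboration of the hindered electron-rich alkene).** Fallback: form the interflavan bond by a cationic route instead. Convert 9 to its silyl enol ether and oxidise (Rubottom, DMDO) to the trans-dihydroflavonol, reduce with NaBH4 to the flavan-3,4-diol, and carry out TiCl4-mediated C4 arylation of tetra-O-benzylcatechin 13 (C8-selective, 3,4-trans favoured), then hydrogenolyse.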